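(The constants are assumed; the rest is arithmetic.)

Reciprocal minutes were the unit I reckoned in: in this flask partner is bid for by starting material, second substrate and third substrate, and each bids at its rate constant times its concentration.

starting material 0.020 M; partner 0.0120 M (in portions, 3); second substrate 0.0200 M; third substrate 4.00 mM; time 5.0 h; the portions of partner follow each other after 40 min, the first at the start

    third substrate + partner → third product (k1 = 5.37 M⁻¹ min⁻¹)
    second substrate + partner → second product (k2 = 0.875 M⁻¹ min⁻¹)
    starting material + partner → target (k3 = 2.24 M⁻¹ min⁻¹)
    second substrate → decomposition product (k4 = 2.16 × 10⁻⁵ min⁻¹)
    starting material + target → side product (k5 = 1.14 M⁻¹ min⁻¹)

* which holds at 5.0 h: what has brought the reaction to rest, or that it has not come to rest (forward and back rates have come level / it is still moving / all of the starting material has reacted)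
* conversion of starting material at 5.0 h
* amount of target at 5.0 h, in percent of the starting material charged

- a species is counted by the starting material in it: one side product counts as two
- the reaction counts as stopped when no species that holds the starting material changes by six tenths of a point or more over the second half of the time
- run time (flask): 5.0 h

For whoever took over the bench: at the start the bids stood at 0.0448 min⁻¹, 0.0175 min⁻¹ and 0.0215 min⁻¹, in that order. I defined the partner share W, the bid of starting material over the sum of the bids, and got W = 0.535. I expected it to drift little: per unit of partner, the bid of third substrate falls faster than that of starting material, 5.37 M⁻¹ min⁻¹ against 2.24 M⁻¹ min⁻¹, while step 5 also draws starting material down. So I held W fixed.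

Partner was the limiting reagent, 0.0120 M against 0.020 M of starting material. Target ever formed in this flask should therefore be W times the partner charge over the starting material charge, 32.1% of the starting material charged. Its half-life by step 5 was 0.51 h as charged, shorter than the run, and each target eaten takes one more starting material, so I committed to a conversion near 64.2%. With that much consumed, I reckoned target's half-life by step 5 at 1.41 h, and the last 2.50 h is less than two of these. So I expected target still present and falling at the end, and I wrote: still moving, and do not quench when partner reads flat, since step 5 has no partner on its left.

The forecast said: it is still moving, with 61.5% conversion and 2.7% target, holding that the “starting material stays in excess and keeps eating the target”. The flask gave: it is still moving, with 60.9% conversion and 2.43% target.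

At 0.836 h the target's half-life by step 5 was 0.65 h, short against the 5.0 h of the run, and at the end this flask held 58.5% in side product against 2.43% in target. Since one side product counts as two, 31.7% had formed as target, beside my 32.1%.

In the neighbour with 0.0050 M of starting material, W becomes 0.223, so 53.5% of its starting material should form as target. That neighbour ended with 32.7% target and 42.4% in side product, which makes 53.9% formed as target, at 75.1% conversion.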